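The target is cut at C8–C9 of ring A, with ring carbons numbered C1–C10 along the target SMILES and C11–C13 as the side chain. C10 ties oxygen-bearing C1 to C9, and C9 is bonded to fusion carbon C8, the neighbour of C7; this is the enolate/alkene pattern left by an oxy-Cope shift. The precursor is a bicyclo[2.2.2]octene cage (bridgeheads C3, C6) from a masked o-benzoquinone Diels–Alder adduct, carrying a C1 isopropenyl carbinol, a C5 ketal and isopropenyl on C7. Its potassium alkoxide breaks C1–C6 and forms C8–C9 in one operation: ring A closes cis-fused, C8 is set, the C6=C7–C11=C12 diene appears, and the C1=C10 enolate is trapped with silicon.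

Key step: step 6

Remarks
- Locants C1–C13 defined above are used for every decalin intermediate; β is the face of H3 and H8, α the opposite face. Bicyclic compounds also carry systematic bicyclo[2.2.2]octane locants in their names.
- Compounds 4–7 are racemic; their SMILES show the enantiomer that is carried on after step 4.
- Assumption: the enantiomers of ketone 7 separate on a polysaccharide chiral phase, and the absolute configuration of the collected enantiomer is assigned by anomalous-dispersion X-ray analysis of a crystalline derivative before material is carried forward.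

Step 1
Reactants: 1 1-(3-hydroxy-4-methoxyphenyl)ethanone; 2 1,1-dimethoxyprop-1-ene
Product: 4 racemic 6-acetyl-3,3,7,7-tetramethoxy-8-methylbicyclo[2.2.2]oct-5-en-2-one (8-methyl syn to the C5=C6 bridge), via masked o-benzoquinone 3 (not isolated)
Conditions: PhI(OAc)2 (1.05 equiv), MeOH, 0 °C, 15 min; then Et3N (3 equiv), 2 (5 equiv), 0 °C to rt
Reagents that add atoms: methanol, CO
Why: Hypervalent-iodine dearomatisation of the guaiacol unit in methanol gives 6,6-dimethoxycyclohexa-2,4-dienone 3, and once the acetic acid is neutralised its acyl-activated diene should undergo an inverse-electron-demand Diels–Alder reaction with the ketene acetal in which the nucleophilic CH(CH3) carbon bonds to the dienone δ-carbon (C3), the acetal carbon bonds to C6, and the methyl group sits endo, syn to the new C7=C8 bond and away from the C2 ketal, so that C3, C4 and C6 are set in one relative configuration.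

Step 2
Reactants: 4
Product: 5 racemic 3,3,7,7-tetramethoxy-8-methyl-6-(prop-1-en-2-yl)bicyclo[2.2.2]oct-5-en-2-one
Conditions: Ph3PCH3Br (1.5 equiv), KOtBu (1.4 equiv), THF, 0 °C; then 4, 0 °C to rt
Reagents that add atoms: methyltriphenylphosphonium bromide, C[P+](c1ccccc1)(c1ccccc1)c1ccccc1.[Br-]
Why: Wittig methylenation reaches only the unhindered methyl ketone, because the C1 carbonyl is boxed in by the quaternary C2 ketal and by bridgehead C6 next to the C5 ketal, and no stereocentre is touched.

Step 3
Reactants: 5
Product: 7 racemic 7,7-dimethoxy-8-methyl-6-(prop-1-en-2-yl)bicyclo[2.2.2]oct-5-en-2-one, via α-methoxy ketone 6 (not isolated)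
Conditions: SmI2 (5 equiv), THF/MeOH (10:1), −78 °C to 0 °C
Reagents that add atoms: none
Why: Samarium diiodide reduction of an α-alkoxy ketone: electron transfer to the C1 carbonyl expels the two C2 methoxy groups one after the other through the samarium enolate, whereas the C5 ketal (not α to the carbonyl, C6 being a bridgehead) and the diene are left alone.

Step 4
Reactants: 7
Product: 8 (1S,4S,8R)-7,7-dimethoxy-8-methyl-6-(prop-1-en-2-yl)bicyclo[2.2.2]oct-5-en-2-one
Conditions: preparative SFC, amylose tris(3,5-dimethylphenylcarbamate) stationary phase, CO2/MeOH, 35 °C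
Reagents that add atoms: none
Why: Chromatographic resolution on a chiral stationary phase makes no bond; the rigid ketone with its diene chromophore suits a polysaccharide phase, and the enantiomer with C3 S, C4 R and C6 S (route locants) is kept.

Step 5
Reactants: 8 (1S,4S,8R)-7,7-dimethoxy-8-methyl-6-(prop-1-en-2-yl)bicyclo[2.2.2]oct-5-en-2-one; 9 2-bromopropene
Product: 11 (1S,2R,4S,8R)-7,7-dimethoxy-8-methyl-2,6-di(prop-1-en-2-yl)bicyclo[2.2.2]oct-5-en-2-ol, via isopropenylmagnesium bromide 10 (not isolated)
Conditions: 9, Mg, THF, 40 °C; LaCl3·2LiCl (1 equiv), THF, 0 °C; then 8, −20 °C to 0 °C; aq. NH4Cl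
Reagents that add atoms: none
Why: Lanthanum-promoted Grignard 1,2-addition suppresses enolisation at C2, and the reagent should enter C1 from the C7=C8 face because the C5 methoxy group that points toward C1 closes the other face, which sets C1 with isopropenyl syn to the alkene bridge as the sigmatropic shift requires.

Step 6
Reactants: 11 (1S,2R,4S,8R)-7,7-dimethoxy-8-methyl-2,6-di(prop-1-en-2-yl)bicyclo[2.2.2]oct-5-en-2-ol; 12 chlorotrimethylsilane
Product: 15 cis-decalin silyl enol ether (3S,4R,8R; C1 OSiMe3 on C1=C10; C5 dimethyl ketal; C6=C7–C11=C12 diene), via potassium alkoxide 13 (not isolated), via potassium enolate 14 (not isolated)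
Conditions: KH (1.5 equiv), 18-crown-6 (1.5 equiv), THF, 0 °C to rt; then 12/Et3N (1:1, 3 equiv), −78 °C to 0 °C
Reagents that add atoms: none
Why: Deprotonation gives the crown-separated potassium alkoxide 13, in which the 1,5-diene C9=C10–C1–C6–C7=C8 is held in a boat by the cage; a concerted [3,3]-sigmatropic shift breaks C1–C6 and forms C8–C9, and the enolate 14, with its double bond fixed at C1=C10, is O-silylated at low temperature. The closest known reaction type is the anionic oxy-Cope rearrangement of 2-alkenylbicyclo[2.2.2]oct-5-en-2-ols to cis-decalin enolates. Ring A (C1–C2–C3–C8–C9–C10) closes as a six-membered carbocycle through the sigmatropic C8–C9 bond, formed via a six-membered boat transition state, while ring B is the former C4–C5/C7=C8 ring of the cage. The new stereocentre C8 is set by the cage geometry: C9 can reach C8 only on the face turned to the C1–C2 bridge, which places H8 cis to H3 and to the C4 methyl group. The step needs the concerted path to outrun C1–C6 heterolysis (a 1,3-shift, or loss of the C5 methoxy group that lies anti to this bond) and needs the carbinol epimer with isopropenyl syn to C7=C8; the enforced boat with C9 already over C8, the poor leaving group and the facial course of step 5 should secure both.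

Step 7
Reactants: 15
Product: 17 dienone–enone (3S,4R,8S; C1 and C5 ketones; C9=C10; C6=C7–C11=C12), via enone ketal 16 (not isolated)
Conditions: Pd(OAc)2 (1.1 equiv), MeCN, rt; filter through Celite; then PPTS (0.2 equiv), acetone/H2O (10:1), rt
Reagents that add atoms: water, O
Why: Saegusa–Ito oxidation converts the silyl enol ether into a C10 enolate of divalent palladium, and syn β-hydride elimination toward ring carbon C9 places the enone double bond at C9=C10, after which pyridinium tosylate hydrolyses the allylic dimethyl ketal to the C5 dienone (acetal hydrolysis) without disturbing C3, C4 or C8.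

Step 8
Reactants: 17
Product: 18 diol (1R,3S,4R,5S,8S; both hydroxyl groups α)
Conditions: NaBH4 (2.5 equiv), CeCl3·7H2O (2.5 equiv), MeOH, −78 °C to −40 °C
Reagents that add atoms: none
Why: Luche 1,2-reduction of both conjugated ketones: in the favoured conformer of the cis-decalin (C9 axial on ring B to avoid allylic strain with the C7 isopropenyl group, C4 methyl equatorial) hydride should add to C5 axially and to C1 from its only open side, both on the convex β face that carries H3 and H8, which sets C1 and C5 with both hydroxyl groups α.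

Step 9
Reactants: 18
Product: 19 bis(triethylsilyl) ether of diol 18
Conditions: TESOTf (2.6 equiv), 2,6-lutidine (4 equiv), CH2Cl2, −78 °C
Reagents that add atoms: triethylsilyl trifluoromethanesulfonate, CC[Si](CC)(CC)OS(=O)(=O)C(F)(F)F
Why: Silyl ether formation with a silyl triflate and a hindered base covers both secondary hydroxyl groups, including the hindered α C1 one, so that no allylic leaving group or O–H bond meets the zerovalent nickel catalyst and the borane of the next step.

Step 10
Reactants: 19
Product: 21 allylic alcohol (7(11)E; C12 hydroxyl cis to C6; C1 and C5 triethylsilyl ethers), via allylboronate 20 (not isolated)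
Conditions: Ni(cod)2 (5 mol %), PCy3 (5 mol %), HBpin (1.3 equiv), toluene, rt; then 3 M aq. NaOH, 30% H2O2, THF, 0 °C
Reagents that add atoms: hydrogen peroxide, OO; pinacolborane, CC1(C)OBOC1(C)C (boron carried only by 20)
Why: Nickel-catalysed 1,4-hydroboration of a 1,3-diene: zerovalent nickel binds C6=C7–C11=C12 in its s-cis form, hydrogen goes to C6 and boron to the terminal C12, so the new tetrasubstituted C7=C11 bond forms with C12 cis to C6, and alkaline peroxide then oxidises the C–B bond in place while the isolated C9=C10 bond stays inert to pinacolborane.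

Step 11
Reactants: 21
Product: 22 C12 formate of 21
Conditions: HCO2H/Ac2O (50 °C, 2 h, gives acetic formic anhydride, 3 equiv); then 21, pyridine, CH2Cl2, −20 °C to 0 °C
Reagents that add atoms: acetic formic anhydride, CC(=O)OC=O (made beforehand from formic acid, O=CO, and acetic anhydride, CC(=O)OC(C)=O)
Why: Formylation with a mixed anhydride: acetic formic anhydride transfers its more electrophilic formyl group to the primary allylic C12 hydroxyl, the only free hydroxyl group in 21.

Step 12
Reactants: 22
Product: 23 C1,C5-diol C12-formate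
Conditions: HF·pyridine, pyridine, THF, 0 °C
Reagents that add atoms: none
Why: Fluoride-driven desilylation under buffered acidic conditions (Si–F bond formation) frees the C1 and C5 hydroxyl groups, and the formate, which basic fluoride or methanolysis would endanger, should survive.

Step 13
Reactants: 23
Product: 24 target CNP0262962.1
Conditions: Ac2O (4 equiv), pyridine, DMAP (0.1 equiv), CH2Cl2, 0 °C to rt
Reagents that add atoms: acetic anhydride, CC(=O)OC(C)=O
Why: DMAP-catalysed acetylation of the two secondary alcohols proceeds with retention at C1 and C5 and completes the target, the primary formate not being exchanged under these mild conditions.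

Compound list
1 | 1-(3-hydroxy-4-methoxyphenyl)ethanone | COc1ccc(C(C)=O)cc1O | starting material
2 | 1,1-dimethoxyprop-1-ene | CC=C(OC)OC | starting material
3 | 3-acetyl-6,6-dimethoxycyclohexa-2,4-dien-1-one (masked o-benzoquinone) | O=C1C=C(C(C)=O)C=CC1(OC)OC | intermediate
4 | racemic 6-acetyl-3,3,7,7-tetramethoxy-8-methylbicyclo[2.2.2]oct-5-en-2-one, 8-methyl syn to C5=C6 (route locants: C1 ketone, C2 and C5 ketals, C4 methyl, C7 acetyl) | O=C1C(OC)(OC)[C@@H]2[C@@H](C)C(OC)(OC)[C@H]1C(C(C)=O)=C2 | intermediate
5 | racemic 3,3,7,7-tetramethoxy-8-methyl-6-(prop-1-en-2-yl)bicyclo[2.2.2]oct-5-en-2-one, 8-methyl syn to C5=C6 | O=C1C(OC)(OC)[C@@H]2[C@@H](C)C(OC)(OC)[C@H]1C(C(C)=C)=C2 | intermediate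
6 | racemic 3,7,7-trimethoxy-8-methyl-6-(prop-1-en-2-yl)bicyclo[2.2.2]oct-5-en-2-one, mixture of C3 epimers | O=C1C(OC)[C@@H]2[C@@H](C)C(OC)(OC)[C@H]1C(C(C)=C)=C2 | intermediate
7 | racemic 7,7-dimethoxy-8-methyl-6-(prop-1-en-2-yl)bicyclo[2.2.2]oct-5-en-2-one, 8-methyl syn to C5=C6 | O=C1C[C@@H]2[C@@H](C)C(OC)(OC)[C@H]1C(C(C)=C)=C2 | intermediate
8 | (1S,4S,8R)-7,7-dimethoxy-8-methyl-6-(prop-1-en-2-yl)bicyclo[2.2.2]oct-5-en-2-one, single enantiomer | O=C1C[C@@H]2[C@@H](C)C(OC)(OC)[C@H]1C(C(C)=C)=C2 | intermediate
9 | 2-bromopropene | C=C(C)Br | starting material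
10 | isopropenylmagnesium bromide | C=C(C)[Mg]Br | intermediate
11 | (1S,2R,4S,8R)-7,7-dimethoxy-8-methyl-2,6-di(prop-1-en-2-yl)bicyclo[2.2.2]oct-5-en-2-ol; C2 isopropenyl and 8-methyl both syn to C5=C6 (route locants: C1 carbinol, C5 ketal, C7 isopropenyl) | C=C(C)[C@@]1(O)C[C@@H]2[C@@H](C)C(OC)(OC)[C@H]1C(C(C)=C)=C2 | intermediate
12 | chlorotrimethylsilane | C[Si](C)(C)Cl | starting material
13 | potassium alkoxide of 11 | C=C(C)[C@@]1([O-])C[C@@H]2[C@@H](C)C(OC)(OC)[C@H]1C(C(C)=C)=C2.[K+] | intermediate
14 | potassium C1=C10 enolate of the cis-decalin (3S,4R,8R), C5 dimethyl ketal, C6=C7–C11=C12 diene | [K+].[O-]C=1C[C@@H]2[C@@H](C)C(OC)(OC)C=C(C(C)=C)[C@@H]2CC=1C | intermediate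
15 | cis-decalin silyl enol ether (3S,4R,8R): C1 OSiMe3 on C1=C10, 10-methyl, 4β-methyl, 5,5-dimethoxy, C6=C7, 7-isopropenyl, H3 and H8 cis | C[Si](C)(C)OC=1C[C@@H]2[C@@H](C)C(OC)(OC)C=C(C(C)=C)[C@@H]2CC=1C | intermediate
16 | enone ketal (3S,4R,8S): C1 ketone, C9=C10, 10-methyl, 4β-methyl, 5,5-dimethoxy, C6=C7, 7-isopropenyl | O=C1C[C@@H]2[C@@H](C)C(OC)(OC)C=C(C(C)=C)[C@@H]2C=C1C | intermediate
17 | dienone–enone (3S,4R,8S): C1 and C5 ketones, C9=C10, 10-methyl, 4β-methyl, C6=C7, 7-isopropenyl | O=C1C[C@@H]2[C@@H](C)C(=O)C=C(C(C)=C)[C@@H]2C=C1C | intermediate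
18 | diol (1R,3S,4R,5S,8S): 1α- and 5α-hydroxyl, C9=C10, 10-methyl, 4β-methyl, C6=C7, 7-isopropenyl | O[C@@H]1C[C@@H]2[C@@H](C)[C@H](O)C=C(C(C)=C)[C@@H]2C=C1C | intermediate
19 | bis(triethylsilyl) ether of 18 (1R,3S,4R,5S,8S) | CC[Si](CC)(CC)O[C@@H]1C[C@@H]2[C@@H](C)[C@H](O[Si](CC)(CC)CC)C=C(C(C)=C)[C@@H]2C=C1C | intermediate
20 | allylboronate (1R,3S,4R,5R,8S,7(11)E): C12 pinacolboryl cis to C6, C1 and C5 triethylsilyl ethers | CC[Si](CC)(CC)O[C@@H]1C[C@@H]2[C@@H](C)[C@H](O[Si](CC)(CC)CC)C/C(=C(/C)CB3OC(C)(C)C(C)(C)O3)[C@@H]2C=C1C | intermediate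
21 | allylic alcohol (1R,3S,4R,5R,8S,7(11)E): C12 hydroxyl cis to C6, C1 and C5 triethylsilyl ethers | CC[Si](CC)(CC)O[C@@H]1C[C@@H]2[C@@H](C)[C@H](O[Si](CC)(CC)CC)C/C(=C(/C)CO)[C@@H]2C=C1C | intermediate
22 | C12 formate of 21 | CC[Si](CC)(CC)O[C@@H]1C[C@@H]2[C@@H](C)[C@H](O[Si](CC)(CC)CC)C/C(=C(/C)COC=O)[C@@H]2C=C1C | intermediate
23 | C1,C5-diol C12-formate (1R,3S,4R,5R,8S,7(11)E) | O[C@@H]1C[C@@H]2[C@@H](C)[C@H](O)C/C(=C(/C)COC=O)[C@@H]2C=C1C | intermediate
24 | CNP0262962.1 (1R,3S,4R,5R,8S,7(11)E): 1α,5α-diacetoxy, 4β-methyl, 10-methyl, C9=C10, C7=C11 bearing C13 methyl and C12 formyloxymethyl cis to C6 | CC(=O)O[C@@H]1C[C@@H]2[C@@H](C)[C@H](OC(C)=O)C/C(=C(/C)COC=O)[C@@H]2C=C1C | target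

Total step count: 13
Longest linear sequence: 13 steps (1 to 24)

Steps most likely to fail

1. Step 6 (key step). The C1–C6 bond may ionise ahead of C8–C9 bond formation, so that the alkoxide collapses by loss of the C5 methoxy group lying anti to that bond or recloses by a 1,3-shift. The fallback is the neutral siloxy-Cope rearrangement, which involves no alkoxide. It sets out from 11: O-silylation with 12 (imidazole, DMF, rt) gives the trimethylsilyl ether of the carbinol F1. Heating this ether in degassed diphenyl ether in base-washed glassware at about 220 °C should effect the thermal oxy-Cope shift through the same boat geometry and deliver silyl enol ether 15 directly, where the route is rejoined.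

2. Step 1. The ketene acetal may be consumed by acid-catalysed addition of methanol, or dienone 3 may dimerise faster than it is intercepted. The fallback separates the oxidation from the cycloaddition. It sets out from 1: oxidation with PhI(OAc)2 in MeOH without a dienophile gives the endo Diels–Alder dimer of 3 F2, which is isolated free of methanol and acid. Thermolysis of this dimer with 2 (10 equiv) in mesitylene in a sealed tube at about 200 °C should regenerate 3 by retro-Diels–Alder reaction and trap it as 4, where the route is rejoined.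

3. Step 10. The fully substituted diene may bind the nickel catalyst too weakly in its s-cis form, so that hydroboration stalls or takes a 1,2-course that loses the alkene geometry. The fallback is palladium-catalysed 1,4-hydrosilylation followed by Tamao–Fleming oxidation. It sets out from 19: Pd(PPh3)4 (zerovalent palladium) and HSiCl3 in benzene at 60 °C should give the allyltrichlorosilane F3 with C12 cis to C6. Ethanolysis (EtOH, Et3N, 0 °C) gives the allyltriethoxysilane F4, and KF/KHCO3/30% H2O2 in THF/MeOH oxidises the C12–Si bond in place to allylic alcohol 21, where the route is rejoined.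

Further compounds
F1 | step 6 | trimethylsilyl ether of carbinol 11 | C=C(C)[C@@]1(O[Si](C)(C)C)C[C@@H]2[C@@H](C)C(OC)(OC)[C@H]1C(C(C)=C)=C2
F2 | step 1 | racemic endo dimer of 3, 6,12-diacetyl-3,3,10,10-tetramethoxytricyclo[6.2.2.0(2,7)]dodeca-5,11-diene-4,9-dione | O=C1C(OC)(OC)[C@@H]2C=C(C(C)=O)[C@H]1[C@H]1C(C(C)=O)=CC(=O)C(OC)(OC)[C@@H]21
F3 | step 10 | C12 trichlorosilyl analogue of 20 (7(11)E, C12 cis to C6) | CC[Si](CC)(CC)O[C@@H]1C[C@@H]2[C@@H](C)[C@H](O[Si](CC)(CC)CC)C/C(=C(/C)C[Si](Cl)(Cl)Cl)[C@@H]2C=C1C
F4 | step 10 | C12 triethoxysilyl analogue of 20 (7(11)E, C12 cis to C6) | CC[Si](CC)(CC)O[C@@H]1C[C@@H]2[C@@H](C)[C@H](O[Si](CC)(CC)CC)C/C(=C(/C)C[Si](OCC)(OCC)OCC)[C@@H]2C=C1C
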